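## Structural features

The target is a flavone: ring A is fused to the 4-pyranone ring C along C4a–C8a, and ring B is attached to C2 of ring C through the single bond C2–C1'. There is no stereocentre and no stereogenic double bond, so nothing has to be set or preserved in three dimensions. Six oxygens sit on the periphery: methyl ethers on C3, C5 and C7 of the chromone and on C4' of ring B, and free phenols on C2' and C5'. The two phenols are para to each other and flank the C4' ether, so ring B is a methoxyhydroquinone, the reduced form of a 2-methoxy-1,4-benzoquinone. Fragile points are this hydroquinone (air oxidation, fastest in base), the C5 ether peri to the C4 carbonyl (cleaved by chelating Lewis acids) and C2 of the pyranone (addition of hard nucleophiles with ring opening). The real difficulty is the differentiation of the oxygens, not the carbon skeleton: two hydroxyls must stay free on ring B while four ethers, one on the same ring, stay methylated, and a late selective demethylation would have no handle to tell O2' and O5' from O3, O5 and O7. The key step uses exactly this pattern: a benzannulation joins an alkyne on C2 (C1' and C6'), a carbene carbon (C5'), a methoxyvinyl unit (C4' and C3') and one carbonyl ligand (C2'), which builds ring B with oxygen on C2', C4' and C5'. Passage through the quinone then removes the one methyl group that is not wanted.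

## Logic of the disconnections

17 to 16: no skeletal bond is cut; the two O–H bonds on O2' and O5' are removed and ring B is raised to the quinone oxidation level. The reason is that in 16 both future phenols are masked in the same way without any protecting group while the C4' ether is untouched. The gain is that the oxygen-differentiation problem is handed to the way the quinone is made. The forward step needs a mild two-electron reductant that ignores the pyranone, and a work-up that keeps air and base away from the product.

16 to 9 and 14 (through 15): the bonds C5'–C6', C1'–C2' and C2'–C3' are cut and the methyl group on O5' is restored. Ring B falls apart into the two alkyne carbons of 9, the carbene carbon and the vinyl carbons of 14, and one carbonyl ligand of 14. Cutting here removes a whole ring in one convergent operation and places every ring B oxygen by the mechanism instead of by protecting-group work. The forward step demands one orientation of alkyne insertion (terminal carbon to the carbene carbon), the phenol pathway over side pathways, and an oxidation that touches ring B only.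

14 to 10 and 11 (through 12 and 13): the bond between the carbene carbon and the vinyl carbon and the O–CH3 bond on the carbene oxygen are cut. This is the standard assembly of an alkoxycarbene complex and reduces 14 to two bulk chemicals. It demands clean α-metalation of 10, attack on a carbonyl ligand instead of the metal, O-alkylation by a hard methylating agent, and gentle handling of an acid-labile enol ether.

9 to 8: the triple bond C1'–C6' is cut, removing the terminal carbon, so the alkyne becomes an aldehyde whose carbon is the future C1'. A one-carbon homologation is the shortest known way to put an ethynyl group on an electron-poor heteroaryl carbon. The demand is a base mild enough for the pyranone C2 and for the conjugated alkyne that is formed.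

8 to 4 and 5 (through 6 and 7): the bonds O1–C2 and C2–C3 are cut, opening ring C into an ortho-hydroxyaryl ketone and a two-carbon ester whose second carbon is already at the aldehyde oxidation level as an acetal. C3 with its methoxy group is the nucleophilic α-carbon of 4 and C2 is the ester carbon of 5. This removes the reduction and re-oxidation that an oxalate-derived ester would need. The forward step asks for a Claisen condensation on an α-alkoxy ketone that carries a free phenol, followed by acid that cyclises and unmasks without touching the aryl ethers.

4 to 1 and 2 (through 3): the aryl–acyl bond C4a–C4 and the O–CH3 bond of the ether that becomes O1 are cut. The arene 1 has only one kind of ring position, so acylation has no regiochemical question, and the new ketone itself directs removal of one neighbouring methyl group by chelation. The demand is mono-acylation, cleavage of exactly one ortho ether and survival of the aliphatic methoxy group.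

## Other disconnections considered

Alternative 1: The cut is the C4a–C8a bond, which opens ring A into the polyketide chain methyl (Z)-8-methoxy-3,5,7-trioxo-9-(2,4,5-trimethoxyphenyl)non-8-enoate A2.
- Forward step: Mg(OMe)2 in methanol would hold the 1,3-dicarbonyl units of A2 in a chelate, chain carbon C6 would attack the ester carbon in an intramolecular Claisen condensation, and enolisation would give the acylphloroglucinol (Z)-2-methoxy-1-(2,4,6-trihydroxyphenyl)-3-(2,4,5-trimethoxyphenyl)prop-2-en-1-one A1.
- In its favour: the folding copies chalcone biosynthesis, creates the ring A oxygen pattern automatically and carries the C2–C1' connection from the start. It needs no transition metal; on reagent cost and on avoiding stoichiometric chromium it is better than the chosen plan.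
- Against it here: A2 is a sensitive poly-β-carbonyl compound that must be assembled by polyanion acylation. Aldol closure onto the C7 ketone and O-cyclisation to a pyranone compete with the Claisen mode, and the enone is open to conjugate addition of methoxide.
- What remains after A1: oxidative closure of ring C, methylation of the two ring A phenols that the folding has just freed (one chelated to the carbonyl), oxidative demethylation of ring B to 16, and reduction to 17.
- Comparison: both plans finish through 16 and the same reduction, so there they are equal. Structurally this alternative makes hydroxyls where the target has ethers and leaves ring B fully methylated where the target has phenols, whereas the chosen plan forms ring B directly at the quinone level. Mechanistically a chelation-controlled choice among three cyclisation modes is harder to predict than the sterically governed insertion of a terminal alkyne. In step count, about four steps to A2, the folding and four more steps exceed the five-step longest sequence of the chosen plan.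

Alternative 2: The cuts are O1–C8a and C4–C4a, so ring C is formed last from ring A as an aryne and from the C2–C3–C4 unit as an acylketene.
- Forward step: CsF would release 3,5-dimethoxybenzyne A6 from 3,5-dimethoxy-2-(trimethylsilyl)phenyl trifluoromethanesulfonate A4. Heating 5-methoxy-2,2-dimethyl-6-(2,4,5-trimethoxyphenyl)-4H-1,3-dioxin-4-one A5 would give, by cycloreversion, the aroylketene 2-methoxy-3-oxo-3-(2,4,5-trimethoxyphenyl)prop-1-en-1-one A7. Addition of the ketone oxygen of A7 to the aryne carbon remote from the neighbouring methoxy group and closure of the aryl anion onto the ketene carbon would give 3,5,7-trimethoxy-2-(2,4,5-trimethoxyphenyl)-4H-chromen-4-one A3.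
- In its favour: this is the most convergent of all the plans, joining the three rings and closing ring C in one operation with every oxygen already methylated. The known preference of a 3-methoxyaryne for attack at the distal carbon points to the right orientation. In convergence it is the equal of the chosen plan and in the number of bonds formed toward the complete skeleton it is better.
- Against it here: the ketene needs a temperature at which fluoride-induced aryne release is already fast, so the two reactive species are unlikely to be present together. Fluoride can add to A7, A7 can dimerise, and a ketone oxygen is a weak nucleophile for an aryne.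
- What remains after A3: ring B must still be told apart from the rest by oxidative demethylation to 16 before reduction to 17. A4 and A5 each need several steps.
- Comparison: structurally A3 carries six methyl ethers and relies on an oxidant to pick the one para pair on ring B, whereas the chosen plan never makes those two ethers. Mechanistically the trapping of an acylketene by an aryne has much thinner precedent than the benzannulation, which is used here on new partners but in its established form. In step count the two plans are close, since A3 is two steps from 17 and the chosen product 16 is one.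

Alternative 3: The cut is C4a–C5, so ring A is built last on a pyranone that derives from kojic acid A10 and already holds ring B.
- Forward step: LiN(SiMe3)2 would deprotonate methyl 4-[5-methoxy-4-oxo-6-(2,4,5-trimethoxyphenyl)-4H-pyran-2-yl]-3-oxobutanoate A9 to an extended enolate. Its ring carbon C4a would attack the ester carbon, and enolisation would give 5,7-dihydroxy-3-methoxy-2-(2,4,5-trimethoxyphenyl)-4H-chromen-4-one A8.
- In its favour: A10 is cheap and already contains the C3 oxygen and the C4 carbonyl, and the closure fixes the 5,7-dioxygenation of ring A without ambiguity. In freedom from heavy-metal carbonyls and in the certainty of the ring A pattern it is better than the chosen plan.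
- Against it here: A9 needs arylation of the pyranone next to the ring oxygen, homologation of the hydroxymethyl arm and a chain extension, well over five steps. The most acidic site of A9 is the methylene between ketone and ester, whose enolate deactivates the very ester that must be attacked, so a polyanion is required. The base can also open the pyranone.
- What remains after A8: two methylations (one of a chelated phenol) to reach A3, then the same ring B oxidation to 16 and reduction to 17.
- Comparison: structurally this plan puts free hydroxyls on ring A, where they are not wanted, and none on ring B. Mechanistically a vinylogous Claisen closure through a polyanion is plausible but depends on the order of deprotonation, whereas the chosen step depends on one steric preference. In step count it is clearly longer.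

Key step: step 5

Remark on the chemistry: in all SMILES strings each carbonyl ligand on chromium is written as Cr=C=O, and the 2-methoxy-1,3-dicarbonyl compounds 6, F1 and F11 are drawn as racemic keto tautomers whose one stereogenic carbon becomes the planar C3 of the pyranone.

## Route

Step 1
Reactants: 1 1,3,5-trimethoxybenzene; 2 methoxyacetyl chloride
Product: 4 1-(2-hydroxy-4,6-dimethoxyphenyl)-2-methoxyethan-1-one, via trimethoxyphenyl ketone 3 (not isolated)
Conditions: AlCl3 (2.5 equiv, added last), CH2Cl2, 0 °C to rt; then 1 M HCl
Reagents that add atoms: none
Why: Friedel–Crafts acylation of the threefold-symmetric arene, which has one kind of ring position and is deactivated after one acylation, gives 3; the excess AlCl3 then chelates the ketone oxygen and one ortho methoxy oxygen in a six-membered ring and chloride removes that methyl group (chelation-directed ortho-demethylation), stopping at the aluminium phenoxide of 4. The aliphatic methoxy group can form only a weaker five-membered chelate and its oxygen is a poorer leaving group, so it should survive at room temperature.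

Step 2
Reactants: 4 1-(2-hydroxy-4,6-dimethoxyphenyl)-2-methoxyethan-1-one; 5 ethyl diethoxyacetate
Product: 8 3,5,7-trimethoxy-4-oxo-4H-chromene-2-carbaldehyde, via 1,3-diketone 6 (not isolated), via diethyl acetal 7 (not isolated)
Conditions: NaH (3.2 equiv), THF, 0 to 65 °C; then AcOH, 6 M HCl, 60 °C
Reagents that add atoms: water, SMILES O (supplies the formyl oxygen in the acetal hydrolysis)
Why: Crossed Claisen condensation: NaH forms the phenoxide and then the ketone enolate of 4, which attacks the non-enolisable, inductively activated ester 5, and formation of the stabilised diketonate of 6 drives the equilibrium. In hot aqueous acid the phenol adds to the new ketone and water is lost (cyclodehydration to the pyranone 7, as in the oxalate route to chromone-2-carboxylates), and the same medium hydrolyses the acetal, so C2 arrives at the aldehyde oxidation level without a redox step.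

Step 3
Reactants: 8 3,5,7-trimethoxy-4-oxo-4H-chromene-2-carbaldehyde
Product: 9 2-ethynyl-3,5,7-trimethoxy-4H-chromen-4-one
Conditions: dimethyl (1-diazo-2-oxopropyl)phosphonate (1.3 equiv), K2CO3 (2 equiv), MeOH/THF, 0 °C to rt
Reagents that add atoms: dimethyl (1-diazo-2-oxopropyl)phosphonate, SMILES CC(=O)C(=[N+]=[N-])P(=O)(OC)OC (its diazo carbon becomes the terminal alkyne carbon)
Why: Seyferth–Gilbert homologation in the Ohira–Bestmann variant: methanolysis of the acetyl group frees the diazomethylphosphonate anion, which adds to the non-enolisable aldehyde and eliminates phosphate to a diazoalkene; loss of N2 and a 1,2-hydrogen shift of the alkylidene carbene give the terminal alkyne. C3 carries a methoxy group and is the α-carbon of the pyranone, so it is not a conjugate acceptor, and carbonate at 0 °C limits attack on C2.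

Step 4
Reactants: 10 methyl vinyl ether; 11 chromium hexacarbonyl Cr(CO)6
Product: 14 pentacarbonyl[methoxy(1-methoxyvinyl)carbene]chromium, via 1-methoxyvinyllithium 12 (not isolated), via lithium acylchromate 13 (not isolated)
Conditions: t-BuLi, THF, −78 to 0 °C; Cr(CO)6, THF, 0 °C to rt; evaporate; Me3OBF4, CH2Cl2, 0 °C
Reagents that add atoms: trimethyloxonium tetrafluoroborate, SMILES C[O+](C)C.F[B-](F)(F)F (the methyl group on the carbene oxygen)
Why: Fischer synthesis of an alkoxycarbene complex: t-BuLi removes the α-vinyl hydrogen of 10, the vinyllithium 12 adds to a carbonyl ligand of 11 to give the acylchromate 13, and the hard oxonium salt alkylates its oxygen. The α-substituted vinyl group makes 14 an analogue of the isolable isopropenyl and dihydropyranyl complexes; it should be filtered through base-washed silica and used at once because the enol ether is acid-labile.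

Step 5
Reactants: 9 2-ethynyl-3,5,7-trimethoxy-4H-chromen-4-one; 14 pentacarbonyl[methoxy(1-methoxyvinyl)carbene]chromium
Product: 16 2-methoxy-5-(3,5,7-trimethoxy-4-oxo-4H-chromen-2-yl)cyclohexa-2,5-diene-1,4-dione, via dimethoxyphenol 15 (not isolated)
Conditions: 14 (1.5 equiv), THF (0.1 M), 50 °C, Ar; then (NH4)2Ce(NO3)6 (7 equiv), MeCN/H2O, 0 °C
Reagents that add atoms: water, SMILES O (supplies the C5' carbonyl oxygen that replaces the methoxy group lost as methanol)
Why: This is a Dötz benzannulation of an alkenyl(alkoxy)carbene complex of zerovalent chromium with a terminal alkyne and oxidative work-up; the closest known cases are the phenol and quinone syntheses from α-alkoxyalkenyl complexes such as the dihydropyranyl one. Thermal loss of one cis carbonyl ligand from 14 opens a site for 9, which inserts into the Cr=C bond (C5'–C6'), and migration of a carbonyl ligand onto the new carbene carbon gives a chromium-bound dienylketene (C1'–C2'). Ring B then closes by a thermal, disrotatory 6π electrocyclisation of this ketene (C2'–C3'), and the cyclohexadienone tautomerises to the 4-methoxyphenol 15, which stays on a Cr(CO)3 fragment. Tetravalent cerium strips the metal and takes two electrons from the para-oxygenated ring; water adds at C5' and methanol leaves, so of the ring B oxygens only the C4' ether keeps its methyl group. No stereocentre is formed. The selectivity needed is regiochemical: C1' with the chromone must bond to the carbonyl carbon and the terminal CH to the carbene carbon, and the size difference between hydrogen and a fully substituted pyranone carbon on a terminal alkyne secures this in the insertion step. The oxidation should be chemoselective because ring A is deactivated by the C4 carbonyl and has no para-dioxygen pair. The triple bond is a vinylogous ynone tempered by O1 and the ring A donors, so insertion may be slower than with alkyl alkynes; hence the excess of 14 and the moderate temperature.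

Step 6
Reactants: 16 2-methoxy-5-(3,5,7-trimethoxy-4-oxo-4H-chromen-2-yl)cyclohexa-2,5-diene-1,4-dione
Product: 17 2-(2,5-dihydroxy-4-methoxyphenyl)-3,5,7-trimethoxy-4H-chromen-4-one (5-O-methyloxyayanin A)
Conditions: Na2S2O4 (5 equiv), EtOAc/H2O (degassed), rt
Reagents that add atoms: none
Why: Two-electron reduction of a 1,4-benzoquinone to its hydroquinone by dithionite in a two-phase system; the pyranone, the C3 enol ether and the aryl ethers are inert to this reagent, and work-up under argon with a slightly acidic wash should guard the product against re-oxidation.

## Compound list

1 | 1,3,5-trimethoxybenzene | COc1cc(OC)cc(OC)c1 | starting material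
2 | methoxyacetyl chloride | COCC(=O)Cl | starting material
3 | 2-methoxy-1-(2,4,6-trimethoxyphenyl)ethan-1-one | COCC(=O)c1c(OC)cc(OC)cc1OC | intermediate (not isolated)
4 | 1-(2-hydroxy-4,6-dimethoxyphenyl)-2-methoxyethan-1-one | COCC(=O)c1c(O)cc(OC)cc1OC | intermediate
5 | ethyl diethoxyacetate | CCOC(OCC)C(=O)OCC | starting material
6 | 4,4-diethoxy-1-(2-hydroxy-4,6-dimethoxyphenyl)-2-methoxybutane-1,3-dione (racemic) | CCOC(OCC)C(=O)C(OC)C(=O)c1c(O)cc(OC)cc1OC | intermediate (not isolated)
7 | 2-(diethoxymethyl)-3,5,7-trimethoxy-4H-chromen-4-one | CCOC(OCC)c1oc2cc(OC)cc(OC)c2c(=O)c1OC | intermediate (not isolated)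
8 | 3,5,7-trimethoxy-4-oxo-4H-chromene-2-carbaldehyde | O=Cc1oc2cc(OC)cc(OC)c2c(=O)c1OC | intermediate
9 | 2-ethynyl-3,5,7-trimethoxy-4H-chromen-4-one | C#Cc1oc2cc(OC)cc(OC)c2c(=O)c1OC | intermediate
10 | methyl vinyl ether | COC=C | starting material
11 | chromium hexacarbonyl Cr(CO)6 | O=C=[Cr](=C=O)(=C=O)(=C=O)(=C=O)=C=O | starting material
12 | 1-methoxyvinyllithium | [Li]C(=C)OC | intermediate (not isolated)
13 | lithium pentacarbonyl(2-methoxyacryloyl)chromate | [Li+].COC(=C)C([O-])=[Cr](=C=O)(=C=O)(=C=O)(=C=O)=C=O | intermediate (not isolated)
14 | pentacarbonyl[methoxy(1-methoxyvinyl)carbene]chromium | COC(C(=C)OC)=[Cr](=C=O)(=C=O)(=C=O)(=C=O)=C=O | intermediate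
15 | 2-(2-hydroxy-4,5-dimethoxyphenyl)-3,5,7-trimethoxy-4H-chromen-4-one | COc1cc(OC)c2c(=O)c(OC)c(-c3cc(OC)c(OC)cc3O)oc2c1 | intermediate (not isolated)
16 | 2-methoxy-5-(3,5,7-trimethoxy-4-oxo-4H-chromen-2-yl)cyclohexa-2,5-diene-1,4-dione | COC1=CC(=O)C(c2oc3cc(OC)cc(OC)c3c(=O)c2OC)=CC1=O | intermediate
17 | 2-(2,5-dihydroxy-4-methoxyphenyl)-3,5,7-trimethoxy-4H-chromen-4-one (5-O-methyloxyayanin A) | COc1cc(OC)c2c(=O)c(OC)c(-c3cc(O)c(OC)cc3O)oc2c1 | target

## Step count and risks

Total step count: 6. Longest linear sequence: 5 steps (steps 1, 2, 3, 5 and 6); step 4 is a one-step branch that joins at step 5.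

Step 5 (key step). The most likely failure is slow or diverted alkyne insertion. The triple bond is conjugated to the pyranone carbonyl and is less nucleophilic than an alkyl alkyne, so thermal decay of the carbene complex, oligomerisation of the alkyne or double insertion may outrun the ketene electrocyclisation. A second hazard is over-oxidation of ring A during the cerium work-up if the oxidant is left too long. The fallback gives up the benzannulation and sets out from 4.
- C-acylation of the lithium dianion of 4 with 2,4,5-trimethoxybenzoyl chloride (LiN(SiMe3)2, THF, −78 °C to rt) would give 1-(2-hydroxy-4,6-dimethoxyphenyl)-2-methoxy-3-(2,4,5-trimethoxyphenyl)propane-1,3-dione F1.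
- Cyclodehydration (H2SO4, AcOH, 90 °C) would give 3,5,7-trimethoxy-2-(2,4,5-trimethoxyphenyl)-4H-chromen-4-one F2, the same compound as A3.
- Oxidative demethylation of the para-dimethoxy pair of ring B with (NH4)2Ce(NO3)6 in MeCN/H2O would return to the route at 16.

Step 4. Three processes threaten the complex: incomplete α-lithiation or decay of the vinyllithium on warming, hydrolysis of the enol ether on acidic supports, and polymerisation through the electron-poor double bond of the carbene-activated vinyl ether. The fallback builds the acylchromate from the other side, setting out from 11 and commercial methyl 2-methoxyacrylate.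
- Saponification (LiOH, THF/H2O) would give 2-methoxyacrylic acid F3.
- (COCl)2 with catalytic DMF would convert it into 2-methoxyacryloyl chloride F4.
- Reduction of 11 with potassium graphite C8K in THF would give dipotassium pentacarbonylchromate F5.
- Acylation of F5 with F4 at −78 °C would give potassium pentacarbonyl(2-methoxyacryloyl)chromate F6, and methylation with Me3OBF4 would come back to the route at 14.

Step 3. The risk is conjugate addition of methoxide or methanol to the new triple bond through the pyranone, or methoxide attack at C2 with ring opening; both are favoured by the electron-poor heterocycle. The fallback installs the alkyne by cross-coupling and sets out from 4.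
- Condensation with N,N-dimethylformamide dimethyl acetal (toluene, 100 °C) would give (Z)-3-(dimethylamino)-1-(2-hydroxy-4,6-dimethoxyphenyl)-2-methoxyprop-2-en-1-one F7.
- Acid (AcOH, 80 °C) would close F7 to 3,5,7-trimethoxy-4H-chromen-4-one F8.
- Zincation at C2 with TMPZnCl·LiCl in THF and quenching with I2 would give 2-iodo-3,5,7-trimethoxy-4H-chromen-4-one F9.
- Sonogashira coupling with ethynyltrimethylsilane (PdCl2(PPh3)2, CuI, Et3N, THF) would give 3,5,7-trimethoxy-2-[(trimethylsilyl)ethynyl]-4H-chromen-4-one F10.
- Desilylation with Bu4NF buffered by AcOH (THF, 0 °C) would rejoin the route at 9 without exposure to methoxide.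

Step 2. The Claisen condensation may stall because the dianion of the α-methoxy ketone is hindered and the dialkoxyacetate is only a moderate electrophile; O-acylation of the phenoxide and retro-Claisen cleavage in the hot acid are the competing processes. The fallback uses the more electrophilic oxalate at the price of a redox pair and sets out from 4.
- Diethyl oxalate with NaOEt in EtOH would give ethyl 4-(2-hydroxy-4,6-dimethoxyphenyl)-3-methoxy-2,4-dioxobutanoate F11.
- HCl in EtOH at reflux would close F11 to ethyl 3,5,7-trimethoxy-4-oxo-4H-chromene-2-carboxylate F12.
- NaBH4 in MeOH/THF at 0 °C would reduce the activated ester to 2-(hydroxymethyl)-3,5,7-trimethoxy-4H-chromen-4-one F13.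
- MnO2 in CH2Cl2 would oxidise F13 and return to the route at 8.

## Further compounds

F1 | step 5 | 1-(2-hydroxy-4,6-dimethoxyphenyl)-2-methoxy-3-(2,4,5-trimethoxyphenyl)propane-1,3-dione (racemic) | COC(C(=O)c1c(O)cc(OC)cc1OC)C(=O)c1cc(OC)c(OC)cc1OC
F2 | step 5 | 3,5,7-trimethoxy-2-(2,4,5-trimethoxyphenyl)-4H-chromen-4-one | COc1cc(OC)c2c(=O)c(OC)c(-c3cc(OC)c(OC)cc3OC)oc2c1
F3 | step 4 | 2-methoxyacrylic acid | COC(=C)C(=O)O
F4 | step 4 | 2-methoxyacryloyl chloride | COC(=C)C(=O)Cl
F5 | step 4 | dipotassium pentacarbonylchromate K2Cr(CO)5 | [K+].[K+].O=C=[Cr-2](=C=O)(=C=O)(=C=O)=C=O
F6 | step 4 | potassium pentacarbonyl(2-methoxyacryloyl)chromate | [K+].COC(=C)C([O-])=[Cr](=C=O)(=C=O)(=C=O)(=C=O)=C=O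
F7 | step 3 | (Z)-3-(dimethylamino)-1-(2-hydroxy-4,6-dimethoxyphenyl)-2-methoxyprop-2-en-1-one | CN(C)/C=C(\OC)C(=O)c1c(O)cc(OC)cc1OC
F8 | step 3 | 3,5,7-trimethoxy-4H-chromen-4-one | COc1cc(OC)c2c(=O)c(OC)coc2c1
F9 | step 3 | 2-iodo-3,5,7-trimethoxy-4H-chromen-4-one | COc1cc(OC)c2c(=O)c(OC)c(I)oc2c1
F10 | step 3 | 3,5,7-trimethoxy-2-[(trimethylsilyl)ethynyl]-4H-chromen-4-one | COc1cc(OC)c2c(=O)c(OC)c(C#C[Si](C)(C)C)oc2c1
F11 | step 2 | ethyl 4-(2-hydroxy-4,6-dimethoxyphenyl)-3-methoxy-2,4-dioxobutanoate (racemic) | CCOC(=O)C(=O)C(OC)C(=O)c1c(O)cc(OC)cc1OC
F12 | step 2 | ethyl 3,5,7-trimethoxy-4-oxo-4H-chromene-2-carboxylate | CCOC(=O)c1oc2cc(OC)cc(OC)c2c(=O)c1OC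
F13 | step 2 | 2-(hydroxymethyl)-3,5,7-trimethoxy-4H-chromen-4-one | OCc1oc2cc(OC)cc(OC)c2c(=O)c1OC
A1 | alternative 1 | (Z)-2-methoxy-1-(2,4,6-trihydroxyphenyl)-3-(2,4,5-trimethoxyphenyl)prop-2-en-1-one | Oc1cc(O)c(C(=O)/C(OC)=C/c2cc(OC)c(OC)cc2OC)c(O)c1
A2 | alternative 1 | methyl (Z)-8-methoxy-3,5,7-trioxo-9-(2,4,5-trimethoxyphenyl)non-8-enoate | COC(=O)CC(=O)CC(=O)CC(=O)/C(OC)=C/c1cc(OC)c(OC)cc1OC
A3 | alternative 2 | 3,5,7-trimethoxy-2-(2,4,5-trimethoxyphenyl)-4H-chromen-4-one | COc1cc(OC)c2c(=O)c(OC)c(-c3cc(OC)c(OC)cc3OC)oc2c1
A4 | alternative 2 | 3,5-dimethoxy-2-(trimethylsilyl)phenyl trifluoromethanesulfonate | COc1cc(OC)c([Si](C)(C)C)c(OS(=O)(=O)C(F)(F)F)c1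
A5 | alternative 2 | 5-methoxy-2,2-dimethyl-6-(2,4,5-trimethoxyphenyl)-4H-1,3-dioxin-4-one | COC1=C(c2cc(OC)c(OC)cc2OC)OC(C)(C)OC1=O
A6 | alternative 2 | 3,5-dimethoxybenzyne (1,2-didehydro-3,5-dimethoxybenzene) | C1#CC(OC)=CC(OC)=C1
A7 | alternative 2 | 2-methoxy-3-oxo-3-(2,4,5-trimethoxyphenyl)prop-1-en-1-one | COC(=C=O)C(=O)c1cc(OC)c(OC)cc1OC
A8 | alternative 3 | 5,7-dihydroxy-3-methoxy-2-(2,4,5-trimethoxyphenyl)-4H-chromen-4-one | COc1c(-c2cc(OC)c(OC)cc2OC)oc2cc(O)cc(O)c2c1=O
A9 | alternative 3 | methyl 4-[5-methoxy-4-oxo-6-(2,4,5-trimethoxyphenyl)-4H-pyran-2-yl]-3-oxobutanoate | COC(=O)CC(=O)Cc1cc(=O)c(OC)c(-c2cc(OC)c(OC)cc2OC)o1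
A10 | alternative 3 | kojic acid (5-hydroxy-2-(hydroxymethyl)-4H-pyran-4-one) | OCc1cc(=O)c(O)co1
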